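**Retrosynthetic overview**

1. Ring C (the 3-methyltetronic acid with its Z-ylidene) is cut at the exocyclic C=C bond: lithiated 4-methoxy-3-methylfuran-2(5H)-one plus the (S)-α-methyl aldehyde 27, then dehydration and O-demethylation.
2. The chain is cut at the CH2–CH2 bond next to ring B: the furylmethyl Grignard reagent from chloride 10 plus the (Z)-allylic chloride 23 under Li2CuCl4 catalysis. Chloride 23 comes from a B-alkyl Suzuki coupling of the Evans-derived (S)-alkene 16 with (Z)-3-iodobut-2-en-1-ol 19.
3. The strategy rests on ring B, a 2,4-disubstituted furan (O1, C2, C3, C4, C5): C2 carries the CH2 bonded to C3 of ring A (the terminal 3-furyl ring) and C4 carries the first chain carbon. The CH2 is therefore a former propargylic carbinol carbon bearing ring A, C2/C3 a former alkyne, and C5/C4 with the attached carbon a former 3-alkoxyacrylate.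
4. A gold-catalysed propargyl Claisen rearrangement forms C3–C4 and a 5-exo heterocyclisation forms O1–C2, from propargyl vinyl ether 5.
5. Ring order: ring A is bought (furan-3-carbaldehyde), ring B is closed in step 3, ring C is brought in preformed in step 16.

Key step: step 3

Remark: the SMILES is read as (S) at the methyl-bearing chain carbon and Z at both the chain alkene and the exocyclic ylidene; 3-methyltetronic acid 28 is taken as a purchasable compound.

**Route**

Step 1
Reactants: 1 furan-3-carbaldehyde; 2 ethynylmagnesium bromide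
Product: 3 rac-1-(furan-3-yl)prop-2-yn-1-ol
Conditions: THF, 0 °C to rt; aq. NH4Cl
Reagents that add atoms: none
Why: Grignard 1,2-addition of the acetylide to the aldehyde gives the propargylic alcohol, whose racemic centre does not matter because it later becomes the CH2 bridge.

Step 2
Reactants: 3 rac-1-(furan-3-yl)prop-2-yn-1-ol; 4 ethyl propiolate
Product: 5 ethyl (E)-3-{[1-(furan-3-yl)prop-2-yn-1-yl]oxy}prop-2-enoate (racemic)
Conditions: N-methylmorpholine (0.2 equiv), CH2Cl2, rt
Reagents that add atoms: none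
Why: Amine-catalysed oxa-Michael addition of the alcohol to the propiolate (via the ammonium allenolate) should give the thermodynamically preferred (E)-β-alkoxyacrylate.

Step 3
Reactants: 5 ethyl (E)-3-{[1-(furan-3-yl)prop-2-yn-1-yl]oxy}prop-2-enoate
Product: 7 ethyl 5-(furan-3-ylmethyl)furan-3-carboxylate, via allenyl formylacetate 6 (not isolated)
Conditions: Ph3PAuCl (2 mol %), AgSbF6 (2 mol %), CH2Cl2, 23 °C
Reagents that add atoms: none
Why: The cationic monovalent gold π-acid Ph3PAu+ SbF6− binds the terminal alkyne of 5, the ester-bearing enol-ether carbon attacks the terminal alkyne carbon through a six-membered oxocarbenium vinylgold species, and cleavage of the propargylic C–O bond completes a net [3,3] propargyl Claisen shift that forms the C3–C4 bond of ring B and gives allene 6. The enol oxygen of the formylacetate in 6 then adds to the gold-activated central allene carbon in a 5-exo-dig closure (O1–C2 bond), and protodeauration at the former carbinol carbon leaves the aromatic furan with the CH2 bridge to ring A. The closest known reaction type is the gold-catalysed propargyl Claisen rearrangement–heterocyclisation of 3-(propargyloxy)acrylates to furan-3-carboxylates. No stereocentre is formed and the racemic carbinol centre of 5 is erased. The step needs the sigmatropic shift to outrun ionisation of the furyl-stabilised propargylic C–O bond, which the carbophilic, non-protic catalyst at ambient temperature and the unhindered terminal alkyne should secure, while the regiochemistry of ring B is fixed by connectivity because only the central allene carbon lies within five-ring reach of the enol oxygen.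

Step 4
Reactants: 7 ethyl 5-(furan-3-ylmethyl)furan-3-carboxylate
Product: 8 [5-(furan-3-ylmethyl)furan-3-yl]methanol
Conditions: LiAlH4, THF, 0 °C
Reagents that add atoms: none
Why: Hydride reduction of the ester gives the primary alcohol and leaves both furan rings untouched.

Step 5
Reactants: 8 [5-(furan-3-ylmethyl)furan-3-yl]methanol
Product: 10 4-(chloromethyl)-2-(furan-3-ylmethyl)furan, via mesylate 9 (not isolated)
Conditions: MsCl, LiCl, 2,4,6-collidine, DMF, 0 °C; used crude
Reagents that add atoms: lithium chloride, [Li+].[Cl-]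
Why: Mesylation and SN2 displacement by chloride in a base-buffered medium should convert the acid-sensitive furylmethyl alcohol into the chloride without exposing the furans to acid.

Step 6
Reactants: 11 (R)-4-benzyl-3-propanoyloxazolidin-2-one; 12 allyl iodide
Product: 14 (R)-4-benzyl-3-[(S)-2-methylpent-4-enoyl]oxazolidin-2-one, via sodium enolate 13 (not isolated)
Conditions: NaN(SiMe3)2, THF, −78 °C; then 12, −78 to −45 °C
Reagents that add atoms: none
Why: Evans asymmetric alkylation, in which the chelated sodium (Z)-enolate is allylated on the face opposite the benzyl group and so sets the (S) methyl-bearing centre that becomes the stereocentre of the target.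

Step 7
Reactants: 14 (R)-4-benzyl-3-[(S)-2-methylpent-4-enoyl]oxazolidin-2-one
Product: 15 (S)-2-methylpent-4-en-1-ol
Conditions: LiBH4, MeOH (1 equiv), Et2O, 0 °C
Reagents that add atoms: none
Why: Reductive cleavage of the imide releases the primary alcohol and the recoverable auxiliary without touching the stereocentre or the alkene.

Step 8
Reactants: 15 (S)-2-methylpent-4-en-1-ol
Product: 16 (S)-tert-butyldimethyl[(2-methylpent-4-en-1-yl)oxy]silane
Conditions: TBSCl, imidazole, CH2Cl2, rt
Reagents that add atoms: tert-butyldimethylsilyl chloride, CC(C)(C)[Si](C)(C)Cl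
Why: Silylation of the primary alcohol gives an ether that withstands the borane, the Grignard reagent and the copper coupling and is later removed by fluoride.

Step 9
Reactants: 17 but-2-yn-1-ol
Product: 19 (Z)-3-iodobut-2-en-1-ol, via cyclic vinylalanate 18 (not isolated)
Conditions: NaAlH2(OCH2CH2OMe)2, THF, 0 °C to rt; then I2, −78 to 0 °C
Reagents that add atoms: iodine, II
Why: Hydroxyl-directed trans-hydroalumination of the propargylic alcohol places aluminium at C3 in a five-membered alanate, and iodinolysis with retention should give the (Z)-vinyl iodide.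

Step 10
Reactants: 16 (S)-tert-butyldimethyl[(2-methylpent-4-en-1-yl)oxy]silane; 19 (Z)-3-iodobut-2-en-1-ol
Product: 21 (2Z,7S)-8-[(tert-butyldimethylsilyl)oxy]-3,7-dimethyloct-2-en-1-ol, via alkylborane 20 (not isolated)
Conditions: 9-BBN, THF, rt; then 19, PdCl2(dppf) (5 mol %), AsPh3, Cs2CO3, DMF–H2O, rt
Reagents that add atoms: none
Why: Anti-Markovnikov hydroboration followed by B-alkyl Suzuki–Miyaura coupling joins the sp3 carbon to the vinyl iodide with retention of the Z geometry, and the stereocentre is remote from the reacting sites.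

Step 11
Reactants: 21 (2Z,7S)-8-[(tert-butyldimethylsilyl)oxy]-3,7-dimethyloct-2-en-1-ol
Product: 23 tert-butyl{[(2S,6Z)-8-chloro-2,6-dimethyloct-6-en-1-yl]oxy}dimethylsilane, via allylic mesylate 22 (not isolated)
Conditions: MsCl, LiCl, 2,4,6-collidine, DMF, 0 °C
Reagents that add atoms: lithium chloride, [Li+].[Cl-]
Why: Mesylation and direct SN2 chloride displacement at the primary allylic carbon should give the chloride without allylic transposition or Z/E isomerisation, as for neryl-type alcohols.

Step 12
Reactants: 10 4-(chloromethyl)-2-(furan-3-ylmethyl)furan; 23 tert-butyl{[(2S,6Z)-8-chloro-2,6-dimethyloct-6-en-1-yl]oxy}dimethylsilane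
Product: 25 tert-butyl({(2S,6Z)-9-[5-(furan-3-ylmethyl)furan-3-yl]-2,6-dimethylnon-6-en-1-yl}oxy)dimethylsilane, via Grignard reagent 24 (not isolated)
Conditions: Mg turnings, THF, 0 °C to rt; then 23, Li2CuCl4 (5 mol %), THF, 0 °C
Reagents that add atoms: none
Why: Magnesium insertion gives the furylmethyl Grignard reagent, and copper-catalysed Grignard–allylic halide cross-coupling (Kochi type) should occur at the unhindered CH2Cl terminus, so the Z alkene and the remote stereocentre are preserved.

Step 13
Reactants: 25 tert-butyl({(2S,6Z)-9-[5-(furan-3-ylmethyl)furan-3-yl]-2,6-dimethylnon-6-en-1-yl}oxy)dimethylsilane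
Product: 26 (2S,6Z)-9-[5-(furan-3-ylmethyl)furan-3-yl]-2,6-dimethylnon-6-en-1-ol
Conditions: Bu4NF, THF, 0 °C to rt
Reagents that add atoms: none
Why: Fluoride-induced desilylation frees the primary alcohol under non-acidic conditions that the furans tolerate.

Step 14
Reactants: 26 (2S,6Z)-9-[5-(furan-3-ylmethyl)furan-3-yl]-2,6-dimethylnon-6-en-1-ol
Product: 27 (2S,6Z)-9-[5-(furan-3-ylmethyl)furan-3-yl]-2,6-dimethylnon-6-enal
Conditions: Dess–Martin periodinane, NaHCO3, CH2Cl2, 0 °C to rt; used at once
Reagents that add atoms: none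
Why: Buffered Dess–Martin oxidation gives the α-methyl aldehyde without acid or base strong enough to enolise it, so the (S) centre should be kept.

Step 15
Reactants: 28 3-methyltetronic acid
Product: 29 4-methoxy-3-methylfuran-2(5H)-one
Conditions: Me2SO4, K2CO3, acetone, reflux
Reagents that add atoms: dimethyl sulfate, COS(=O)(=O)OC
Why: O-Alkylation of the vinylogous acid under mild base gives the 4-methyl ether, which masks the acidic proton for the enolate chemistry.

Step 16
Reactants: 29 4-methoxy-3-methylfuran-2(5H)-one; 27 (2S,6Z)-9-[5-(furan-3-ylmethyl)furan-3-yl]-2,6-dimethylnon-6-enal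
Product: 31 5-{(2S,6Z)-9-[5-(furan-3-ylmethyl)furan-3-yl]-1-hydroxy-2,6-dimethylnon-6-en-1-yl}-4-methoxy-3-methylfuran-2(5H)-one (mixture at the two new centres), via lithium furanolate 30 (not isolated)
Conditions: LiN(iPr)2, THF, −78 °C; then 27, −78 °C; AcOH quench
Reagents that add atoms: none
Why: Deprotonation at C5 gives the aromatic 2-furanolate, which undergoes aldol addition through C5 at −78 °C faster than it enolises the aldehyde; the two new stereocentres are uncontrolled and are removed in step 17.

Step 17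
Reactants: 31 5-{(2S,6Z)-9-[5-(furan-3-ylmethyl)furan-3-yl]-1-hydroxy-2,6-dimethylnon-6-en-1-yl}-4-methoxy-3-methylfuran-2(5H)-one
Product: 33 (5Z)-5-{(2S,6Z)-9-[5-(furan-3-ylmethyl)furan-3-yl]-2,6-dimethylnon-6-en-1-ylidene}-4-methoxy-3-methylfuran-2(5H)-one, via mesylate 32 (not isolated)
Conditions: MsCl, Et3N, CH2Cl2, 0 °C; then DBU, 0 °C to rt
Reagents that add atoms: none
Why: Mesylation and DBU-mediated E1cB elimination through the acidic C5–H give the exocyclic alkene, with the Z isomer favoured because it avoids the clash between the chain and the 4-methoxy group, and the much less acidic allylic stereocentre should not be deprotonated.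

Step 18
Reactants: 33 (5Z)-5-{(2S,6Z)-9-[5-(furan-3-ylmethyl)furan-3-yl]-2,6-dimethylnon-6-en-1-ylidene}-4-methoxy-3-methylfuran-2(5H)-one
Product: 34 (5Z)-5-{(2S,6Z)-9-[5-(furan-3-ylmethyl)furan-3-yl]-2,6-dimethylnon-6-en-1-ylidene}-4-hydroxy-3-methylfuran-2(5H)-one (target)
Conditions: LiCl, DMSO, 50 °C; then cold 0.5 M HCl
Reagents that add atoms: none
Why: Nucleophilic demethylation, in which chloride attacks the O-methyl carbon (SN2) and expels the stabilised tetronate, is a neutral method that should spare the furans, both alkenes and the stereocentre, and brief cold acidification liberates the tetronic acid.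

**Compound list**

1 | furan-3-carbaldehyde | O=Cc1ccoc1 | starting material
2 | ethynylmagnesium bromide | C#C[Mg]Br | starting material
3 | rac-1-(furan-3-yl)prop-2-yn-1-ol | OC(C#C)c1ccoc1 | intermediate
4 | ethyl propiolate | CCOC(=O)C#C | starting material
5 | ethyl (E)-3-{[1-(furan-3-yl)prop-2-yn-1-yl]oxy}prop-2-enoate (racemic) | CCOC(=O)/C=C/OC(C#C)c1ccoc1 | intermediate
6 | ethyl 2-formyl-5-(furan-3-yl)penta-3,4-dienoate (stereoisomer mixture) | CCOC(=O)C(C=O)C=C=Cc1ccoc1 | intermediate
7 | ethyl 5-(furan-3-ylmethyl)furan-3-carboxylate | CCOC(=O)c1coc(Cc2ccoc2)c1 | intermediate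
8 | [5-(furan-3-ylmethyl)furan-3-yl]methanol | OCc1coc(Cc2ccoc2)c1 | intermediate
9 | [5-(furan-3-ylmethyl)furan-3-yl]methyl methanesulfonate | CS(=O)(=O)OCc1coc(Cc2ccoc2)c1 | intermediate
10 | 4-(chloromethyl)-2-(furan-3-ylmethyl)furan | ClCc1coc(Cc2ccoc2)c1 | intermediate
11 | (R)-4-benzyl-3-propanoyloxazolidin-2-one | CCC(=O)N1[C@H](Cc2ccccc2)COC1=O | starting material
12 | allyl iodide | C=CCI | starting material
13 | sodium (Z)-1-[(R)-4-benzyl-2-oxooxazolidin-3-yl]prop-1-en-1-olate | C/C=C(\[O-])N1[C@H](Cc2ccccc2)COC1=O.[Na+] | intermediate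
14 | (R)-4-benzyl-3-[(S)-2-methylpent-4-enoyl]oxazolidin-2-one | O=C([C@@H](C)CC=C)N1[C@H](Cc2ccccc2)COC1=O | intermediate
15 | (S)-2-methylpent-4-en-1-ol | OC[C@@H](C)CC=C | intermediate
16 | (S)-tert-butyldimethyl[(2-methylpent-4-en-1-yl)oxy]silane | CC(C)(C)[Si](C)(C)OC[C@@H](C)CC=C | intermediate
17 | but-2-yn-1-ol | CC#CCO | starting material
18 | sodium cyclic (Z)-vinylalanate (five-membered O–Al–C(CH3)=CH–CH2 ring, aluminium bearing two 2-methoxyethoxy groups) | CC1=CCO[Al-]1(OCCOC)OCCOC.[Na+] | intermediate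
19 | (Z)-3-iodobut-2-en-1-ol | C/C(I)=C/CO | intermediate
20 | (S)-9-{5-[(tert-butyldimethylsilyl)oxy]-4-methylpentyl}-9-borabicyclo[3.3.1]nonane | CC(C)(C)[Si](C)(C)OC[C@@H](C)CCCB1C2CCCC1CCC2 | intermediate
21 | (2Z,7S)-8-[(tert-butyldimethylsilyl)oxy]-3,7-dimethyloct-2-en-1-ol | CC(C)(C)[Si](C)(C)OC[C@@H](C)CCC/C(C)=C\CO | intermediate
22 | (2Z,7S)-8-[(tert-butyldimethylsilyl)oxy]-3,7-dimethyloct-2-en-1-yl methanesulfonate | CC(C)(C)[Si](C)(C)OC[C@@H](C)CCC/C(C)=C\COS(C)(=O)=O | intermediate
23 | tert-butyl{[(2S,6Z)-8-chloro-2,6-dimethyloct-6-en-1-yl]oxy}dimethylsilane | CC(C)(C)[Si](C)(C)OC[C@@H](C)CCC/C(C)=C\CCl | intermediate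
24 | {[5-(furan-3-ylmethyl)furan-3-yl]methyl}magnesium chloride | Cl[Mg]Cc1coc(Cc2ccoc2)c1 | intermediate
25 | tert-butyl({(2S,6Z)-9-[5-(furan-3-ylmethyl)furan-3-yl]-2,6-dimethylnon-6-en-1-yl}oxy)dimethylsilane | CC(C)(C)[Si](C)(C)OC[C@@H](C)CCC/C(C)=C\CCc1coc(Cc2ccoc2)c1 | intermediate
26 | (2S,6Z)-9-[5-(furan-3-ylmethyl)furan-3-yl]-2,6-dimethylnon-6-en-1-ol | OC[C@@H](C)CCC/C(C)=C\CCc1coc(Cc2ccoc2)c1 | intermediate
27 | (2S,6Z)-9-[5-(furan-3-ylmethyl)furan-3-yl]-2,6-dimethylnon-6-enal | O=C[C@@H](C)CCC/C(C)=C\CCc1coc(Cc2ccoc2)c1 | intermediate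
28 | 3-methyltetronic acid (4-hydroxy-3-methylfuran-2(5H)-one) | CC1=C(O)COC1=O | starting material
29 | 4-methoxy-3-methylfuran-2(5H)-one | COC1=C(C)C(=O)OC1 | intermediate
30 | lithium 4-methoxy-3-methylfuran-2-olate | [Li+].[O-]c1occ(OC)c1C | intermediate
31 | 5-{(2S,6Z)-9-[5-(furan-3-ylmethyl)furan-3-yl]-1-hydroxy-2,6-dimethylnon-6-en-1-yl}-4-methoxy-3-methylfuran-2(5H)-one (mixture at C5 and the carbinol carbon) | COC1=C(C)C(=O)OC1C(O)[C@@H](C)CCC/C(C)=C\CCc2coc(Cc3ccoc3)c2 | intermediate
32 | methanesulfonate of 31 | COC1=C(C)C(=O)OC1C(OS(C)(=O)=O)[C@@H](C)CCC/C(C)=C\CCc2coc(Cc3ccoc3)c2 | intermediate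
33 | (5Z)-5-{(2S,6Z)-9-[5-(furan-3-ylmethyl)furan-3-yl]-2,6-dimethylnon-6-en-1-ylidene}-4-methoxy-3-methylfuran-2(5H)-one | CC1=C(OC)/C(=C/[C@@H](C)CCC/C(C)=C\CCc2coc(Cc3ccoc3)c2)OC1=O | intermediate
34 | (5Z)-5-{(2S,6Z)-9-[5-(furan-3-ylmethyl)furan-3-yl]-2,6-dimethylnon-6-en-1-ylidene}-4-hydroxy-3-methylfuran-2(5H)-one | CC1=C(O)/C(=C/[C@@H](C)CCC/C(C)=C\CCc2coc(Cc3ccoc3)c2)OC1=O | target

**Step count**

Total steps: 18. Longest linear sequence: 11 steps (steps 1–5, 12–14 and 16–18; the branch through steps 6–8, 10 and 11 is equally long).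

**Steps most likely to fail**

Step 3 (key step). The furyl-stabilised propargylic C–O bond may ionise, or the terminal alkyne and the enolised formylacetate may oligomerise on gold, faster than the sigmatropic shift, so ring B would not close cleanly. The fallback builds the difurylmethane by cross-coupling and sets out from 1. Reduction of 1 with NaBH4 in MeOH gives furan-3-ylmethanol F1, PBr3 in Et2O at 0 °C converts it into 3-(bromomethyl)furan F2, and zinc dust with LiCl in THF inserts to give (furan-3-ylmethyl)zinc bromide F3. Negishi coupling of F3 with purchased ethyl 5-bromofuran-3-carboxylate under Pd(PPh3)4 (zerovalent palladium) in THF would give ester 7, where the route is rejoined.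

Step 12. Wurtz-type homocoupling may occur during magnesium insertion into the labile chloride 10, or the organocopper species may attack the γ-carbon of the allylic chloride (SN2′) and give the branched isomer. The fallback replaces the Grignard reagent by a sulfone-stabilised carbanion and sets out from 10 and 23. Displacement of chloride in 10 with PhSO2Na in DMF gives 2-(furan-3-ylmethyl)-4-[(phenylsulfonyl)methyl]furan F4. Deprotonation with n-BuLi in THF at −78 °C gives its α-lithio derivative F5, which is alkylated at the primary carbon of 23 to the sulfone tert-butyl({(2S,6Z)-9-[5-(furan-3-ylmethyl)furan-3-yl]-2,6-dimethyl-9-(phenylsulfonyl)non-6-en-1-yl}oxy)dimethylsilane F6. Reductive desulfonylation with Na(Hg) and Na2HPO4 in MeOH–THF at −20 °C would give 25, where the route is rejoined.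

Step 18. The SN2 demethylation may be slow, and the prolonged heating then needed could isomerise the exocyclic alkene or degrade the furan rings. The fallback changes the O-protecting group to one cleaved by fluoride at 0 °C and sets out from 28 and 27. Mitsunobu O-alkylation of 28 with 2-(trimethylsilyl)ethanol (PPh3, DIAD, THF) gives 3-methyl-4-[2-(trimethylsilyl)ethoxy]furan-2(5H)-one F7. Lithiation with LiN(iPr)2 in THF at −78 °C gives lithium 3-methyl-4-[2-(trimethylsilyl)ethoxy]furan-2-olate F8, which adds to 27 to give the aldol adduct 5-{(2S,6Z)-9-[5-(furan-3-ylmethyl)furan-3-yl]-1-hydroxy-2,6-dimethylnon-6-en-1-yl}-3-methyl-4-[2-(trimethylsilyl)ethoxy]furan-2(5H)-one F9. Mesylation (MsCl, Et3N) gives the methanesulfonate of the aldol adduct F10, and DBU elimination gives (5Z)-5-{(2S,6Z)-9-[5-(furan-3-ylmethyl)furan-3-yl]-2,6-dimethylnon-6-en-1-ylidene}-3-methyl-4-[2-(trimethylsilyl)ethoxy]furan-2(5H)-one F11. Bu4NF in THF at 0 °C then fragments the silylethyl group and, after mild acidification, would give target 34.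

**Further compounds**

F1 | step 3 | furan-3-ylmethanol | OCc1ccoc1
F2 | step 3 | 3-(bromomethyl)furan | BrCc1ccoc1
F3 | step 3 | (furan-3-ylmethyl)zinc bromide | Br[Zn]Cc1ccoc1
F4 | step 12 | 2-(furan-3-ylmethyl)-4-[(phenylsulfonyl)methyl]furan | O=S(=O)(Cc1coc(Cc2ccoc2)c1)c1ccccc1
F5 | step 12 | α-lithio derivative of F4 | [Li+].[CH-](c1coc(Cc2ccoc2)c1)S(=O)(=O)c1ccccc1
F6 | step 12 | tert-butyl({(2S,6Z)-9-[5-(furan-3-ylmethyl)furan-3-yl]-2,6-dimethyl-9-(phenylsulfonyl)non-6-en-1-yl}oxy)dimethylsilane | CC(C)(C)[Si](C)(C)OC[C@@H](C)CCC/C(C)=C\CC(c1coc(Cc2ccoc2)c1)S(=O)(=O)c1ccccc1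
F7 | step 18 | 3-methyl-4-[2-(trimethylsilyl)ethoxy]furan-2(5H)-one | CC1=C(OCC[Si](C)(C)C)COC1=O
F8 | step 18 | lithium 3-methyl-4-[2-(trimethylsilyl)ethoxy]furan-2-olate | [Li+].[O-]c1occ(OCC[Si](C)(C)C)c1C
F9 | step 18 | 5-{(2S,6Z)-9-[5-(furan-3-ylmethyl)furan-3-yl]-1-hydroxy-2,6-dimethylnon-6-en-1-yl}-3-methyl-4-[2-(trimethylsilyl)ethoxy]furan-2(5H)-one | CC1=C(OCC[Si](C)(C)C)C(OC1=O)C(O)[C@@H](C)CCC/C(C)=C\CCc2coc(Cc3ccoc3)c2
F10 | step 18 | methanesulfonate of F9 | CC1=C(OCC[Si](C)(C)C)C(OC1=O)C(OS(C)(=O)=O)[C@@H](C)CCC/C(C)=C\CCc2coc(Cc3ccoc3)c2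
F11 | step 18 | (5Z)-5-{(2S,6Z)-9-[5-(furan-3-ylmethyl)furan-3-yl]-2,6-dimethylnon-6-en-1-ylidene}-3-methyl-4-[2-(trimethylsilyl)ethoxy]furan-2(5H)-one | CC1=C(OCC[Si](C)(C)C)/C(=C/[C@@H](C)CCC/C(C)=C\CCc2coc(Cc3ccoc3)c2)OC1=O
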